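Remark on the chemistry: acerosin has no stereogenic centre or axis, so it is one achiral compound and the single-enantiomer requirement is met automatically. The flavone structures 1, 5 and 10 were checked atom by atom against the target SMILES and need no correction.

## Structural features

Acerosin (10) is a flavone: a benzene ring A fused to a 4-pyranone ring C (4H-chromen-4-one), with an aryl ring B joined to C2 by the single bond C2–C1′. Ring A is fully substituted, carrying 5-OH, 6-OMe, 7-OH and 8-OMe between the fusion atoms C4a and C8a, and ring B is an isovanillyl unit (3′-OH, 4′-OMe). The molecule has no stereocentre and no hindered axis, so the plan needs no stereochemical control element. The fragile parts are the three free phenols, which oxidise easily once deprotonated, and the pyranone ring, which strong base can open and re-close through the 5-oxygen (Wessely–Moser isomerisation). The real difficulty is not the skeleton but the alternating OH/OMe pattern on ring A, which cannot be reached by selective methylation of a polyhydroxy flavone because the hydroxyls that must stay free, the 7-OH above all, are the most reactive ones. The key step exploits C6 and C8 of ring A: without their methoxy groups these are the only ring-A C–H positions, C6 lying between the 5-OH and 7-OH carbons and C8 between the 7-OH carbon and C8a, which bears the pyranone ether oxygen O1 (not a phenol) while C8 is also para to the 5-OH. These two carbons are therefore the most nucleophilic sites of the whole flavone, so bromine can mark them and copper-mediated exchange of Br for OMe then brings in each oxygen already methylated, with no phenol having to be protected or distinguished.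

## Logic of the disconnections

First cut, 10 back to 5 and 6. The bonds cut are the two aryl carbon–oxygen bonds C6–OMe and C8–OMe of 10. Cutting there lets each methoxy group arrive as a unit from 6, so none of the hydroxyls of 10 has to be methylated selectively. The gain is that ring A falls from five oxygen substituents to three and becomes a plain 5,7-dihydroxy ring. The demand on the forward step is a twofold C–O coupling at two carbons that each have two ortho neighbours, on a ring that is a polyphenoxide under the conditions. Substitution must outrun reduction of C–Br to C–H at both sites, the half-converted species 7 and 8 must both react on, and the product leaves the flask as its salt 9, which must be protonated without air oxidation. 5 is deliberately used with its hydroxyls free: deprotonation makes it soluble in the methoxide medium, the ortho phenoxides can guide copper to the C–Br bonds, and no deprotection follows. A benzyl-masked variant is held in reserve.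

Second cut, 5 back to 1 and 2. The bonds cut are C6–Br and C8–Br. These are exactly the carbons that 1 offers to an electrophile, so no directing or protecting group is needed. The gain is a commercial flavone that already holds the complete carbon skeleton, the three hydroxyls and the 4′-methoxy group of 10. The demand is that exactly two equivalents of 2 are consumed by ring A. The monobromides 3 and 4 both converge on 5, but ring B (C2′ and C6′, ortho and para to the 3′-hydroxyl) and C3 must stay untouched, and the reaction must stop before ipso-attack on 5.

End point. 1, 2 and 6 are catalogue chemicals, so no further cut is needed.

## Other disconnections considered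

Alternative 1: The cut is the O1–C8a bond of ring C, so the protected flavone A1 is traced back to the 1,3-diaryl-1,3-diketone A2, whose A-ring aryl group has no oxygen ortho to the carbonyl.
- Forward key step: anodic oxidation would remove an electron from the trialkoxyaryl ring or the enol of A2. The enol oxygen on C2 would bond to the ortho ring carbon, and loss of a second electron and two protons would close the six-membered pyranone of A1. The cathode consumes the protons, so no chemical oxidant is needed.
- In its favour: A2 would come convergently from an A-ring methyl ketone and a B-ring ester by Claisen condensation. The C6 and C8 methoxy groups and the C7 oxygen are in place from the start, the A-ring aryl group is symmetric so both ortho carbons are the same, and no halogen or transition metal is used.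
- Against it here: A1 still has hydrogen at C5, so the 5-hydroxyl of 10 would have to be added later by a carbonyl-directed C–H oxygenation at the last free position of a crowded ring. The closure is an oxidation of a very electron-rich system in which attack on the wrong aryl ring (held back only by the pivalate), coupling at the central carbon, benzyl-ether oxidation and over-oxidation of A1 would all compete. Two protecting groups must also come off at the end.
- Comparison: in structure the alternative builds ring C and the whole skeleton from simple aromatics, which the chosen plan does not attempt. On that point, on independence from a natural flavone and on freedom from halogen and copper waste it is the better plan. Its fixed methoxy pattern is at least the equal of the chosen plan, since no reduction back to C–H can blur it. In mechanism it rests on radical-cation C–O bond formation with much thinner analogy than copper-mediated methoxylation of bromophenols. In step economy about seven operations would stand against two.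

Alternative 2: The cut is made at the two ring-A carbon–oxygen bonds ortho to the acyl carbon (the later C5–O and C8a–O), at the acetophenone stage, and the product of the key step is the diacetate A3.
- Forward key step: the E-configured O-methyl oxime A4 (nitrogen lone pair turned towards the ring), derived from acetosyringone A5, would be cyclopalladated at an ortho C–H. Oxidation to palladium(IV) by an iodine(III) diacetate oxidant and C–O reductive elimination would give the aryl acetate, and repetition on the other side would give A3.
- In its favour: A5 is a cheap commodity that already has the 6-OMe/7-O/8-OMe array. The substrate is symmetric, so both ortho positions are equivalent. Oxime-ether-directed ortho-acetoxylation is an established reaction type, and A3 is a fully oxygenated A-ring ketone of the kind from which flavones are classically built.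
- Against it here: each ortho C–H lies between the oxime carbon and a methoxy group, and the first acetate would twist the oxime out of the ring plane and hinder the second palladation, so clean double oxygenation is doubtful. The oxime ether of a di-ortho-substituted ketone must then be hydrolysed in the presence of three aryl esters. The pyranone and ring B still have to be attached (aroylation, Baker–Venkataraman shift, cyclodehydration, deprotection), with acyl migration among neighbouring oxygens a standing risk.
- Comparison: both plans oxygenate two C–H positions of ring A. The chosen plan uses the innate nucleophilicity of the intact flavone and delivers OMe directly, whereas the alternative needs a directing group that must be installed and removed and delivers esters that must be unmasked again. The alternative is the better on raw-material cost and independence from a natural flavone, and equal in having no regiochemical ambiguity. It is weaker on the certainty of its key step and far longer (around eight steps against two).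

Alternative 3: The cut removes the carbonyl carbon C4 from both neighbours (C4a–C4 and C4–C3), and the product of the key step is the ynone A6, assembled from the aryl iodide A7, the terminal alkyne A8 and carbon monoxide A9.
- Forward key step: palladium(0) would add into the C–I bond of A7, A9 would insert to give an aroyl–palladium species, and transfer of the copper acetylide of A8 followed by reductive elimination would give A6. Removal of one ortho benzyl group, 6-endo oxa-Michael closure and debenzylation would follow.
- In its favour: it is highly convergent, making two C–C bonds and joining both halves in one operation. All oxygens are in place and masked, the A ring is symmetric so either ortho oxygen can close the pyranone, the ynone-to-flavone closure is known chemistry, and ring B is easily varied.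
- Against it here: A7 is a hexasubstituted, pentaoxygenated benzene with differentiated benzyl and methyl ethers and is itself a multi-step target. Its iodide sits between two benzyloxy groups on a very electron-rich ring, so oxidative addition and acyl transfer would be slow, and direct alkynylation without A9, alkyne homocoupling and C–I reduction would compete. A9 is a toxic gas. The cyclisation must choose 6-endo over 5-exo (aurone) closure, and the first benzyl group cannot be removed by hydrogenolysis while the alkyne is present.
- Comparison: in structure this plan assembles the skeleton and is the better one for convergence and analogue work. It is the equal of the chosen plan in fixing the oxygen pattern before the key step. Its protected, non-polar intermediates would be easier to purify than the polyphenols of the chosen plan, which is a point in its favour. In mechanism both are late metal-mediated couplings at hindered ring-A carbons, but the chosen one is helped by ortho phenoxides and close analogy on the same ring type, while the alternative works against steric crowding. In step economy some nine to ten steps (including A7) would stand against two.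

Key step: step 2

## Route

Step 1
Reactants: 1 diosmetin; 2 N-bromosuccinimide
Product: 5 6,8-dibromodiosmetin, via 6-bromodiosmetin 3 (not isolated), via 8-bromodiosmetin 4 (not isolated)
Conditions: NBS (2.05 equiv, in portions), DMF, 0 °C → rt, dark; aq. Na2S2O3, then H2O
Reagents that add atoms: N-bromosuccinimide, O=C1CCC(=O)N1Br
Why: Electrophilic aromatic bromination: ring A of 1 is a phloroglucinol-type ring whose only C–H positions, C6 and C8, are ortho/para to the 5- and 7-hydroxyls, so it should take up both bromine atoms at 0 °C before the less activated ring B (further deactivated by the attached pyranone) or C3 reacts. Both monobromides 3 and 4 remain activated and converge on 5; exact stoichiometry and a reductive quench guard against ipso-overbromination.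

Step 2
Reactants: 5 6,8-dibromodiosmetin; 6 sodium methoxide
Product: 10 acerosin, via 6-bromo-8-methoxydiosmetin 7 (not isolated), via 8-bromo-6-methoxydiosmetin 8 (not isolated), via trisodium acerosin triphenoxide 9 (not isolated)
Conditions: NaOMe (25% in MeOH, ca. 15 equiv), CuBr (0.4 equiv), DMF, 110 °C, Ar; then 1 M aq. HCl, 0 °C
Reagents that add atoms: sodium methoxide, C[O-].[Na+]
Why: Copper(I) bromide and excess methoxide form a copper(I) methoxide (methoxycuprate) that is held near each C–Br bond by the neighbouring phenoxide, adds oxidatively into the C–Br bond to give an aryl–copper(III) methoxide and then forms the aryl–OMe bond by reductive elimination, once at C6 and once at C8, regenerating copper(I). The closest known reaction type is the Ullmann-type copper-catalysed methoxylation of ortho-bromophenols with sodium methoxide in DMF (3,5-dibromo-4-hydroxybenzaldehyde to syringaldehyde) and of 6,8-dihalo-5,7-dihydroxyflavones. No ring is closed and no stereocentre is created. The selectivity needed is substitution over hydrodebromination at both carbons, which a large excess of methoxide, little free methanol, exclusion of oxygen and the copper-binding ortho phenoxides should secure. Chemoselectivity follows from the substrate: only C6 and C8 carry halogen, so ring B and C3 cannot react and methoxy can only appear where step 1 placed bromine. Base-induced opening and re-closure of the pyranone through the 5-oxygen maps 5 and 9 onto themselves and merely interconverts 7 and 8 (written as neutral phenols although present as phenoxides), both of which lead to 9, so it cannot change the outcome. Cold acidification under argon protonates 9 to 10.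

## Compound list

1 | diosmetin, 5,7-dihydroxy-2-(3-hydroxy-4-methoxyphenyl)-4H-chromen-4-one | COc1ccc(-c2cc(=O)c3c(O)cc(O)cc3o2)cc1O | starting material
2 | N-bromosuccinimide, 1-bromopyrrolidine-2,5-dione | O=C1CCC(=O)N1Br | starting material
3 | 6-bromodiosmetin, 6-bromo-5,7-dihydroxy-2-(3-hydroxy-4-methoxyphenyl)-4H-chromen-4-one | COc1ccc(-c2cc(=O)c3c(O)c(Br)c(O)cc3o2)cc1O | intermediate
4 | 8-bromodiosmetin, 8-bromo-5,7-dihydroxy-2-(3-hydroxy-4-methoxyphenyl)-4H-chromen-4-one | COc1ccc(-c2cc(=O)c3c(O)cc(O)c(Br)c3o2)cc1O | intermediate
5 | 6,8-dibromodiosmetin, 6,8-dibromo-5,7-dihydroxy-2-(3-hydroxy-4-methoxyphenyl)-4H-chromen-4-one | COc1ccc(-c2cc(=O)c3c(O)c(Br)c(O)c(Br)c3o2)cc1O | intermediate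
6 | sodium methoxide | C[O-].[Na+] | starting material
7 | 6-bromo-8-methoxydiosmetin, 6-bromo-5,7-dihydroxy-2-(3-hydroxy-4-methoxyphenyl)-8-methoxy-4H-chromen-4-one | COc1ccc(-c2cc(=O)c3c(O)c(Br)c(O)c(OC)c3o2)cc1O | intermediate
8 | 8-bromo-6-methoxydiosmetin, 8-bromo-5,7-dihydroxy-2-(3-hydroxy-4-methoxyphenyl)-6-methoxy-4H-chromen-4-one | COc1ccc(-c2cc(=O)c3c(O)c(OC)c(O)c(Br)c3o2)cc1O | intermediate
9 | trisodium acerosin triphenoxide, trisodium salt of 10 at the 5-, 7- and 3′-oxygens | COc1ccc(-c2cc(=O)c3c([O-])c(OC)c([O-])c(OC)c3o2)cc1[O-].[Na+].[Na+].[Na+] | intermediate
10 | acerosin, 5,7-dihydroxy-2-(3-hydroxy-4-methoxyphenyl)-6,8-dimethoxy-4H-chromen-4-one (achiral) | COc1ccc(-c2cc(=O)c3c(O)c(OC)c(O)c(OC)c3o2)cc1O | target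

## Step count and least certain steps

Total step count: 2. Longest linear sequence: 2 steps (1 → 5 → 10). The route has only two steps, so the key step and the single other step are both discussed.

Step 2 (key step). The most likely failure is reductive loss of bromine at one or both carbons in competition with C–O coupling. The trianionic ring is very electron-rich, so copper insertion is slow, while methanol, methoxide and DMF can all deliver hydrogen to an aryl–copper or aryl radical intermediate. Oxidative degradation of the hot polyphenoxide by traces of air is the second risk. The fallback sets out from 5 and comes back at 10:
- 5 is benzylated at the 7- and 3′-hydroxyls (benzyl bromide, K2CO3, DMF, rt; the chelated 5-OH stays free) to give 7-(benzyloxy)-2-[3-(benzyloxy)-4-methoxyphenyl]-6,8-dibromo-5-hydroxy-4H-chromen-4-one F1.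
- This soluble, only singly deprotonatable substrate is methoxylated with 6 and copper(I) in DMF to 7-(benzyloxy)-2-[3-(benzyloxy)-4-methoxyphenyl]-5-hydroxy-6,8-dimethoxy-4H-chromen-4-one F2, which can be chromatographed free of reduced material.
- Hydrogenolysis (H2, Pd/C, THF–MeOH, rt) removes both benzyl groups to give 10.

All three operations are standard types: Williamson benzylation, Ullmann-type methoxylation of an O-alkylated haloflavone, and benzyl ether hydrogenolysis.

Step 1. The most likely failure is loss of control over the number and position of bromine atoms: incomplete bromination, ipso-attack on the already brominated ring, or bromination of ring B next to the free 3′-hydroxyl. Correcting this is harder because the polar, poorly soluble phenols are difficult to separate. The fallback sets out from 1 and comes back at 10: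
- 1 is first benzylated selectively at the 7- and 3′-hydroxyls (benzyl bromide, K2CO3, DMF) to 7-(benzyloxy)-2-[3-(benzyloxy)-4-methoxyphenyl]-5-hydroxy-4H-chromen-4-one F3, a soluble compound that can be purified by chromatography.
- Its ring A, still activated by the free 5-hydroxyl and the 7-ether while ring B is now only a diether, is dibrominated with 2 to 7-(benzyloxy)-2-[3-(benzyloxy)-4-methoxyphenyl]-6,8-dibromo-5-hydroxy-4H-chromen-4-one F1.
- F1 is carried on by copper-mediated methoxylation with 6 to 7-(benzyloxy)-2-[3-(benzyloxy)-4-methoxyphenyl]-5-hydroxy-6,8-dimethoxy-4H-chromen-4-one F2 and by hydrogenolysis to 10, as in the fallback for step 2.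

## Further compounds

F1 | step 2 | 7-(benzyloxy)-2-[3-(benzyloxy)-4-methoxyphenyl]-6,8-dibromo-5-hydroxy-4H-chromen-4-one | COc1ccc(-c2cc(=O)c3c(O)c(Br)c(OCc4ccccc4)c(Br)c3o2)cc1OCc1ccccc1
F2 | step 2 | 7-(benzyloxy)-2-[3-(benzyloxy)-4-methoxyphenyl]-5-hydroxy-6,8-dimethoxy-4H-chromen-4-one | COc1ccc(-c2cc(=O)c3c(O)c(OC)c(OCc4ccccc4)c(OC)c3o2)cc1OCc1ccccc1
F3 | step 1 | 7-(benzyloxy)-2-[3-(benzyloxy)-4-methoxyphenyl]-5-hydroxy-4H-chromen-4-one | COc1ccc(-c2cc(=O)c3c(O)cc(OCc4ccccc4)cc3o2)cc1OCc1ccccc1
A1 | alternative 1 | 7-(benzyloxy)-6,8-dimethoxy-2-[4-methoxy-3-(pivaloyloxy)phenyl]-4H-chromen-4-one | COc1ccc(-c2cc(=O)c3cc(OC)c(OCc4ccccc4)c(OC)c3o2)cc1OC(=O)C(C)(C)C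
A2 | alternative 1 | 1-[4-(benzyloxy)-3,5-dimethoxyphenyl]-3-[4-methoxy-3-(pivaloyloxy)phenyl]propane-1,3-dione | COc1ccc(C(=O)CC(=O)c2cc(OC)c(OCc3ccccc3)c(OC)c2)cc1OC(=O)C(C)(C)C
A3 | alternative 2 | (E)-2,6-diacetoxy-3,5-dimethoxy-4-(pivaloyloxy)acetophenone O-methyl oxime | CO/N=C(\C)c1c(OC(C)=O)c(OC)c(OC(=O)C(C)(C)C)c(OC)c1OC(C)=O
A4 | alternative 2 | (E)-3,5-dimethoxy-4-(pivaloyloxy)acetophenone O-methyl oxime | CO/N=C(\C)c1cc(OC)c(OC(=O)C(C)(C)C)c(OC)c1
A5 | alternative 2 | acetosyringone, 1-(4-hydroxy-3,5-dimethoxyphenyl)ethanone | CC(=O)c1cc(OC)c(O)c(OC)c1
A6 | alternative 3 | 3-[3-(benzyloxy)-4-methoxyphenyl]-1-[2,4,6-tris(benzyloxy)-3,5-dimethoxyphenyl]prop-2-yn-1-one | COc1ccc(C#CC(=O)c2c(OCc3ccccc3)c(OC)c(OCc3ccccc3)c(OC)c2OCc2ccccc2)cc1OCc1ccccc1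
A7 | alternative 3 | 1,3,5-tris(benzyloxy)-2-iodo-4,6-dimethoxybenzene | COc1c(OCc2ccccc2)c(I)c(OCc2ccccc2)c(OC)c1OCc1ccccc1
A8 | alternative 3 | 2-(benzyloxy)-4-ethynyl-1-methoxybenzene | C#Cc1ccc(OC)c(OCc2ccccc2)c1
A9 | alternative 3 | carbon monoxide | [C-]#[O+]
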